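The route grows the benzene ring onto a finished, enantiopure oxygen heterocycle (ring B). Ring A (C4a, C5, C6, C7, C8, C8a) carries O1 on C8a para to the C6 oxygen and a methyl on C8 beside C8a. This is the hydroquinone monoether pattern of a Dötz benzannulation in which O1 is the alkoxy oxygen of the carbene itself. In one operation the carbene carbon (C8a), its exocyclic alkene (C4a=C5), 1-(trimethylsilyl)propyne (C8, C7) and one CO (C6) become ring A. The precursor is a pentacarbonylchromium 2-oxacyclohexylidene complex with a 3-methylidene group and the C2 quaternary stereocentre, set by Sharpless epoxidation of geraniol.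

Key step: step 8

Remark: locants O1 to C8a always mean the chromane atoms of the target; the R/S label at the quaternary carbon changes in some intermediates (for example 10) only because CIP priorities change; simple salts made by deprotonation (lithium anion of 10, phenoxide of 14, carboxylate of 22) count as ionised forms of the numbered compounds.

Step 1
Reactants: 1 geraniol
Product: 2 [(2R,3R)-3-methyl-3-(4-methylpent-3-en-1-yl)oxiran-2-yl]methanol
Conditions: Ti(OiPr)4 (cat.), D-(−)-diethyl tartrate (cat.), t-BuOOH, 4 Å molecular sieves, CH2Cl2, −20 °C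
Reagents that add atoms: tert-butyl hydroperoxide, CC(C)(C)OO
Why: Sharpless asymmetric epoxidation, in which the titanium tartrate peroxide complex binds the allylic hydroxyl and delivers oxygen to one face of the 2,3-alkene only, so that D-(−)-tartrate sets both epoxide carbons as R (C3 being the later chromane C2) and the remote 6,7-alkene is left alone.

Step 2
Reactants: 2 [(2R,3R)-3-methyl-3-(4-methylpent-3-en-1-yl)oxiran-2-yl]methanol
Product: 3 (3R)-3,7-dimethyloct-6-ene-1,3-diol
Conditions: NaAlH2(OCH2CH2OMe)2, THF, 0 °C to rt; aqueous potassium sodium tartrate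
Reagents that add atoms: none
Why: Hydroxyl-directed reductive opening of a 2,3-epoxy alcohol, the aluminium-bound alkoxide delivering hydride intramolecularly to C2 so that the C3–O bond and its configuration are retained in the 1,3-diol.

Step 3
Reactants: 3 (3R)-3,7-dimethyloct-6-ene-1,3-diol
Product: 4 (3R)-1-iodo-3,7-dimethyloct-6-en-3-ol
Conditions: I2, PPh3, imidazole, CH2Cl2, 0 °C to rt
Reagents that add atoms: iodine, II
Why: Appel-type iodination, in which only the unhindered primary hydroxyl forms the alkoxyphosphonium ion that iodide displaces by SN2, the tertiary hydroxyl being too hindered to react.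

Step 4
Reactants: 4 (3R)-1-iodo-3,7-dimethyloct-6-en-3-ol
Product: 5 triethyl{[(3R)-1-iodo-3,7-dimethyloct-6-en-3-yl]oxy}silane
Conditions: Et3SiOTf, 2,6-lutidine, CH2Cl2, −78 to 0 °C
Reagents that add atoms: triethylsilyl trifluoromethanesulfonate, CC[Si](CC)(CC)OS(=O)(=O)C(F)(F)F
Why: Silyl triflate silylation of a tertiary alcohol, needed because the free alkoxide would quench the acetylide and close an oxetane onto the iodide in the next step.

Step 5
Reactants: 5 triethyl{[(3R)-1-iodo-3,7-dimethyloct-6-en-3-yl]oxy}silane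
Product: 7 (5R)-5,9-dimethyldec-8-en-1-yn-5-ol, via alkyne triethylsilyl ether 6 (not isolated)
Conditions: LiC≡CH·H2NCH2CH2NH2, DMSO, 10 °C to rt; aqueous work-up; then n-Bu4NF, THF, rt
Reagents that add atoms: lithium acetylide (ethylenediamine complex), [Li]C#C
Why: SN2 alkylation of lithium acetylide by the primary iodide in a dipolar aprotic solvent, followed by fluoride cleavage of the Si–O bond, the stereocentre taking no part.

Step 6
Reactants: 7 (5R)-5,9-dimethyldec-8-en-1-yn-5-ol; 8 hexacarbonylchromium
Product: 10 pentacarbonyl[(6S)-6-methyl-6-(4-methylpent-3-en-1-yl)oxan-2-ylidene]chromium, via Cr(CO)5(THF) 9 (not isolated)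
Conditions: Cr(CO)6, THF, hν, rt, Ar; then 7, rt, dark
Reagents that add atoms: none
Why: Alkynol cycloisomerisation at zerovalent chromium, in which the η2-alkyne complex formed from Cr(CO)5(THF) rearranges to the vinylidene and the tertiary hydroxyl adds to its electrophilic metal-bound carbon to close the six-membered Fischer carbene (a reaction known for pent-4-yn-1-ols), with no bond to the stereocentre broken.

Step 7
Reactants: 10 pentacarbonyl[(6S)-6-methyl-6-(4-methylpent-3-en-1-yl)oxan-2-ylidene]chromium
Product: 12 pentacarbonyl[(6R)-6-methyl-3-methylidene-6-(4-methylpent-3-en-1-yl)oxan-2-ylidene]chromium, via Mannich base complex 11 (not isolated)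
Conditions: n-BuLi, THF, −78 °C; [CH2=NMe2]I, −78 °C to rt; then SiO2
Reagents that add atoms: N,N-dimethylmethylideneammonium iodide (Eschenmoser's salt), C=[N+](C)C.[I-]
Why: Mannich reaction of the acidic α-CH2 of an alkoxycarbene complex (as its lithium anion) with the iminium salt, then E1cB loss of dimethylamine on silica, an α-methylenation of the kind used for cyclic alkoxycarbene complexes.

Step 8
Reactants: 12 pentacarbonyl[(6R)-6-methyl-3-methylidene-6-(4-methylpent-3-en-1-yl)oxan-2-ylidene]chromium; 13 1-(trimethylsilyl)propyne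
Product: 14 (2R)-2,8-dimethyl-2-(4-methylpent-3-en-1-yl)-7-(trimethylsilyl)chroman-6-ol
Conditions: 13 (3 equiv), THF, 55 °C, Ar; then air, rt, filtration through SiO2
Reagents that add atoms: none
Why: Dötz benzannulation: thermal loss of one CO from zerovalent chromium lets the alkyne bind and insert into the Cr=C8a bond with its methyl-bearing carbon joining C8a, and CO insertion at the new carbene carbon C7 gives a chromium-bound dienylketene. Ring A then closes by 6π electrocyclisation of this ketene, which makes the C6–C5 bond, and enolisation of the resulting cyclohexadienone gives the phenol. The closest known reaction type is the benzannulation of alkenyl(alkoxy)carbene pentacarbonylchromium complexes with silyl-substituted alkynes. No stereocentre is formed; C2 and the O1–C2 bond sit in the alkoxy ring of the carbene, are not touched, and keep the configuration set in step 1. The selectivity needed is the sense of alkyne insertion, and the bulky SiMe3 group should take the position next to the CO-derived carbon C6 so that CH3 ends on C8, while the unsubstituted exocyclic CH2 (C5) keeps the electrocyclisation unhindered.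

Step 9
Reactants: 14 (2R)-2,8-dimethyl-2-(4-methylpent-3-en-1-yl)-7-(trimethylsilyl)chroman-6-ol
Product: 15 [(2R)-6-methoxy-2,8-dimethyl-2-(4-methylpent-3-en-1-yl)chroman-7-yl]trimethylsilane
Conditions: MeI, K2CO3, DMF, rt
Reagents that add atoms: iodomethane, CI
Why: Williamson methylation of the phenoxide, which also takes the oxidation-prone hydroquinone monoether out of play.

Step 10
Reactants: 15 [(2R)-6-methoxy-2,8-dimethyl-2-(4-methylpent-3-en-1-yl)chroman-7-yl]trimethylsilane
Product: 16 (2R)-6-methoxy-2,8-dimethyl-2-(4-methylpent-3-en-1-yl)chromane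
Conditions: CF3CO2H, CH2Cl2, −10 to 0 °C; aqueous NaHCO3
Reagents that add atoms: none
Why: Ipso-protodesilylation (electrophilic aromatic substitution), protonation at C7 being favoured by the ortho methoxy group and the β-silicon effect so that the C–Si bond should break at low temperature before the side-chain alkene is protonated.

Step 11
Reactants: 16 (2R)-6-methoxy-2,8-dimethyl-2-(4-methylpent-3-en-1-yl)chromane
Product: 17 (2E)-5-[(2R)-6-methoxy-2,8-dimethylchroman-2-yl]-2-methylpent-2-en-1-ol
Conditions: SeO2 (cat.), t-BuOOH, salicylic acid (cat.), CH2Cl2, 0 °C to rt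
Reagents that add atoms: selenium dioxide, O=[Se]=O; tert-butyl hydroperoxide, CC(C)(C)OO
Why: SeO2 allylic oxidation (ene reaction then [2,3]-sigmatropic shift), which on a trisubstituted alkene attacks the methyl group trans to the chain and so gives the E allylic alcohol.

Step 12
Reactants: 17 (2E)-5-[(2R)-6-methoxy-2,8-dimethylchroman-2-yl]-2-methylpent-2-en-1-ol
Product: 18 (2R)-2-[(3E)-5-bromo-4-methylpent-3-en-1-yl]-6-methoxy-2,8-dimethylchromane
Conditions: CBr4, PPh3, CH2Cl2, 0 °C
Reagents that add atoms: carbon tetrabromide, BrC(Br)(Br)Br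
Why: Appel bromination, bromide displacing the alkoxyphosphonium group at the primary allylic carbon by SN2 with the E alkene unchanged.

Step 13
Reactants: 18 (2R)-2-[(3E)-5-bromo-4-methylpent-3-en-1-yl]-6-methoxy-2,8-dimethylchromane
Product: 20 (4E)-7-[(2R)-6-methoxy-2,8-dimethylchroman-2-yl]-4-methylhept-4-enal, via N-cyclohexyl imine 19 (not isolated)
Conditions: N-cyclohexylethanimine, LiN(i-Pr)2, THF, −78 °C; then 18, −78 to 0 °C; aqueous oxalic acid, rt
Reagents that add atoms: N-cyclohexylethanimine, CC=NC1CCCCC1; water, O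
Why: Aza-enolate (metalloenamine) alkylation, the lithiated acetaldehyde imine displacing the primary allylic bromide by SN2 and mild acid hydrolysis of the imine freeing the aldehyde two carbons longer.

Step 14
Reactants: 20 (4E)-7-[(2R)-6-methoxy-2,8-dimethylchroman-2-yl]-4-methylhept-4-enal
Product: 21 methyl (2Z,6E)-9-[(2R)-6-methoxy-2,8-dimethylchroman-2-yl]-2,6-dimethylnona-2,6-dienoate
Conditions: (CF3CH2O)2P(O)CH(CH3)CO2Me, KN(SiMe3)2, 18-crown-6, THF, −78 °C
Reagents that add atoms: methyl 2-[bis(2,2,2-trifluoroethoxy)phosphoryl]propanoate, COC(=O)C(C)P(=O)(OCC(F)(F)F)OCC(F)(F)F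
Why: Still–Gennari variant of the Horner–Wadsworth–Emmons olefination, in which the electron-poor phosphonate and the crown-complexed potassium ion make elimination from the kinetic adduct fast and so give the Z trisubstituted enoate.

Step 15
Reactants: 21 methyl (2Z,6E)-9-[(2R)-6-methoxy-2,8-dimethylchroman-2-yl]-2,6-dimethylnona-2,6-dienoate
Product: 22 (2Z,6E)-9-[(2R)-6-methoxy-2,8-dimethylchroman-2-yl]-2,6-dimethylnona-2,6-dienoic acid
Conditions: LiOH, THF/MeOH/H2O, rt to 40 °C; then aqueous HCl to pH 3
Reagents that add atoms: lithium hydroxide, [Li+].[OH-]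
Why: Saponification of the methyl ester by acyl–oxygen cleavage, conditions under which neither alkene nor the quaternary centre is affected.

Compound list
1 | geraniol, (2E)-3,7-dimethylocta-2,6-dien-1-ol | CC(C)=CCC/C(C)=C/CO | starting material
2 | [(2R,3R)-3-methyl-3-(4-methylpent-3-en-1-yl)oxiran-2-yl]methanol | OC[C@H]1O[C@]1(C)CCC=C(C)C | intermediate
3 | (3R)-3,7-dimethyloct-6-ene-1,3-diol | OCC[C@@](C)(CCC=C(C)C)O | intermediate
4 | (3R)-1-iodo-3,7-dimethyloct-6-en-3-ol | ICC[C@@](C)(CCC=C(C)C)O | intermediate
5 | triethyl{[(3R)-1-iodo-3,7-dimethyloct-6-en-3-yl]oxy}silane | ICC[C@@](C)(CCC=C(C)C)O[Si](CC)(CC)CC | intermediate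
6 | {[(5R)-5,9-dimethyldec-8-en-1-yn-5-yl]oxy}triethylsilane | C#CCC[C@@](C)(CCC=C(C)C)O[Si](CC)(CC)CC | intermediate (not isolated)
7 | (5R)-5,9-dimethyldec-8-en-1-yn-5-ol | C#CCC[C@@](C)(CCC=C(C)C)O | intermediate
8 | hexacarbonylchromium | O=C=[Cr](=C=O)(=C=O)(=C=O)(=C=O)=C=O | starting material
9 | pentacarbonyl(tetrahydrofuran)chromium | O=C=[Cr-](=C=O)(=C=O)(=C=O)(=C=O)[O+]1CCCC1 | intermediate (not isolated)
10 | pentacarbonyl[(6S)-6-methyl-6-(4-methylpent-3-en-1-yl)oxan-2-ylidene]chromium | O=C=[Cr](=C=O)(=C=O)(=C=O)(=C=O)=C1CCC[C@@](C)(CCC=C(C)C)O1 | intermediate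
11 | pentacarbonyl[(6R)-3-[(dimethylamino)methyl]-6-methyl-6-(4-methylpent-3-en-1-yl)oxan-2-ylidene]chromium (both C3 epimers) | CN(C)CC1CC[C@@](C)(CCC=C(C)C)OC1=[Cr](=C=O)(=C=O)(=C=O)(=C=O)=C=O | intermediate (not isolated)
12 | pentacarbonyl[(6R)-6-methyl-3-methylidene-6-(4-methylpent-3-en-1-yl)oxan-2-ylidene]chromium | C=C1CC[C@@](C)(CCC=C(C)C)OC1=[Cr](=C=O)(=C=O)(=C=O)(=C=O)=C=O | intermediate
13 | 1-(trimethylsilyl)propyne | CC#C[Si](C)(C)C | starting material
14 | (2R)-2,8-dimethyl-2-(4-methylpent-3-en-1-yl)-7-(trimethylsilyl)chroman-6-ol | Oc1c([Si](C)(C)C)c(C)c2c(c1)CC[C@@](C)(CCC=C(C)C)O2 | intermediate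
15 | [(2R)-6-methoxy-2,8-dimethyl-2-(4-methylpent-3-en-1-yl)chroman-7-yl]trimethylsilane | COc1c([Si](C)(C)C)c(C)c2c(c1)CC[C@@](C)(CCC=C(C)C)O2 | intermediate
16 | (2R)-6-methoxy-2,8-dimethyl-2-(4-methylpent-3-en-1-yl)chromane | COc1cc(C)c2c(c1)CC[C@@](C)(CCC=C(C)C)O2 | intermediate
17 | (2E)-5-[(2R)-6-methoxy-2,8-dimethylchroman-2-yl]-2-methylpent-2-en-1-ol | COc1cc(C)c2c(c1)CC[C@@](C)(CC/C=C(\C)CO)O2 | intermediate
18 | (2R)-2-[(3E)-5-bromo-4-methylpent-3-en-1-yl]-6-methoxy-2,8-dimethylchromane | COc1cc(C)c2c(c1)CC[C@@](C)(CC/C=C(\C)CBr)O2 | intermediate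
19 | (4E)-N-cyclohexyl-7-[(2R)-6-methoxy-2,8-dimethylchroman-2-yl]-4-methylhept-4-en-1-imine | COc1cc(C)c2c(c1)CC[C@@](C)(CC/C=C(\C)CCC=NC3CCCCC3)O2 | intermediate (not isolated)
20 | (4E)-7-[(2R)-6-methoxy-2,8-dimethylchroman-2-yl]-4-methylhept-4-enal | COc1cc(C)c2c(c1)CC[C@@](C)(CC/C=C(\C)CCC=O)O2 | intermediate
21 | methyl (2Z,6E)-9-[(2R)-6-methoxy-2,8-dimethylchroman-2-yl]-2,6-dimethylnona-2,6-dienoate | COc1cc(C)c2c(c1)CC[C@@](C)(CC/C=C(\C)CC/C=C(/C)C(=O)OC)O2 | intermediate
22 | (2Z,6E)-9-[(2R)-6-methoxy-2,8-dimethylchroman-2-yl]-2,6-dimethylnona-2,6-dienoic acid | COc1cc(C)c2c(c1)CC[C@@](C)(CC/C=C(\C)CC/C=C(/C)C(=O)O)O2 | target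

Total step count: 15. Longest linear sequence: 15 steps (1 to 22).

Steps most likely to fail

1. Step 8. Alkyne insertion into the hindered chromium–carbon double bond may be slow enough for the electron-poor exocyclic alkene to add to itself and oligomerise. Insertion may also occur in the reverse sense, or the sequence may stop at a silicon-stabilised dienylketene whose alkene geometry does not allow electrocyclisation. In the fallback ring A is bought and ring B is closed at O1–C8a by Pd-catalysed aryl ether formation, which again leaves the C2–O bond alone. It sets out from 5 and returns at 16. 4-Methoxy-2-methylaniline is iodinated at its free ortho position (ICl, AcOH) to 2-iodo-4-methoxy-6-methylaniline F1, and Sandmeyer bromination (t-BuONO, CuBr2, MeCN) gives 2-bromo-1-iodo-5-methoxy-3-methylbenzene F2. Iodide 5 is turned by t-BuLi and 9-methoxy-9-borabicyclo[3.3.1]nonane into its alkylborate, which is coupled at the C–I bond of F2 (PdCl2[1,1'-bis(diphenylphosphino)ferrocene], K3PO4, DMF; B-alkyl Suzuki–Miyaura coupling) to triethyl{[(3R)-1-(2-bromo-5-methoxy-3-methylphenyl)-3,7-dimethyloct-6-en-3-yl]oxy}silane F3. n-Bu4NF then frees (3R)-1-(2-bromo-5-methoxy-3-methylphenyl)-3,7-dimethyloct-6-en-3-ol F4, and Pd(OAc)2 with 2-(di-tert-butylphosphino)-1,1'-binaphthyl and Cs2CO3 in toluene at 80 °C should close the chromane to 16 with the configuration at C2 retained.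

2. Step 6. The alkyne-to-vinylidene rearrangement at chromium and the 6-endo attack by the hindered tertiary hydroxyl may both be slow, so that loss of the labile Cr(CO)5 fragment or proton loss to the cyclic enol ether wins. In the fallback the ring is closed by C-alkylation of a preformed carbene followed by alkoxy exchange at the carbene carbon. It sets out from 3 and 8 and returns at 10. Hexacarbonylchromium 8 is treated with MeLi and then Me3OBF4 to give pentacarbonyl(1-methoxyethylidene)chromium F5. Diol 3 is converted at −78 °C ((CF3SO2)2O, 2,6-di-tert-butylpyridine, CH2Cl2) into its primary triflate, (3R)-3-hydroxy-3,7-dimethyloct-6-en-1-yl trifluoromethanesulfonate F6, which is added cold to the lithium anion of F5 (n-BuLi, THF, −78 °C). C-alkylation should give pentacarbonyl[(5S)-5-hydroxy-1-methoxy-5,9-dimethyldec-8-en-1-ylidene]chromium F7. A catalytic amount of NaOMe should then let the tertiary alkoxide displace methoxide at the carbene carbon and close the six-membered ring of 10, without touching the C–O bond of the stereocentre.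

3. Step 7. The liberated dimethylamine may add back to the new alkene or attack the carbene carbon (aminolysis), or the elimination may stay incomplete. In the fallback the methylene carbon is brought in as an ether and lost as methanol on a basic surface, so that no nitrogen nucleophile is ever present. It sets out from 10 and returns at 12. The lithium anion of 10 (n-BuLi, THF, −78 °C) is alkylated with chloromethyl methyl ether to pentacarbonyl[(6R)-3-(methoxymethyl)-6-methyl-6-(4-methylpent-3-en-1-yl)oxan-2-ylidene]chromium F8, and passage over basic Al2O3 should eliminate methanol to give 12.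

Further compounds
F1 | step 8 | 2-iodo-4-methoxy-6-methylaniline | COc1cc(C)c(N)c(I)c1
F2 | step 8 | 2-bromo-1-iodo-5-methoxy-3-methylbenzene | COc1cc(C)c(Br)c(I)c1
F3 | step 8 | triethyl{[(3R)-1-(2-bromo-5-methoxy-3-methylphenyl)-3,7-dimethyloct-6-en-3-yl]oxy}silane | COc1cc(C)c(Br)c(c1)CC[C@@](C)(CCC=C(C)C)O[Si](CC)(CC)CC
F4 | step 8 | (3R)-1-(2-bromo-5-methoxy-3-methylphenyl)-3,7-dimethyloct-6-en-3-ol | COc1cc(C)c(Br)c(c1)CC[C@@](C)(CCC=C(C)C)O
F5 | step 6 | pentacarbonyl(1-methoxyethylidene)chromium | COC(C)=[Cr](=C=O)(=C=O)(=C=O)(=C=O)=C=O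
F6 | step 6 | (3R)-3-hydroxy-3,7-dimethyloct-6-en-1-yl trifluoromethanesulfonate | O=S(=O)(OCC[C@@](C)(CCC=C(C)C)O)C(F)(F)F
F7 | step 6 | pentacarbonyl[(5S)-5-hydroxy-1-methoxy-5,9-dimethyldec-8-en-1-ylidene]chromium | COC(CCC[C@@](C)(CCC=C(C)C)O)=[Cr](=C=O)(=C=O)(=C=O)(=C=O)=C=O
F8 | step 7 | pentacarbonyl[(6R)-3-(methoxymethyl)-6-methyl-6-(4-methylpent-3-en-1-yl)oxan-2-ylidene]chromium | COCC1CC[C@@](C)(CCC=C(C)C)OC1=[Cr](=C=O)(=C=O)(=C=O)(=C=O)=C=O
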